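(Readings and results are calculated with made-up constants, and the scatter is random.)

How many questions stand on this flask? 3, and they are these:

* share of over-reaction product in over-reaction product plus target at 40 min
* share of over-reaction product in over-reaction product plus target at 4.0 d
* which of over-reaction product and target there is more of at 4.0 d

- south: substrate 0.50 M; coupling partner 0.60 M; free catalyst 2.5 mM; second catalyst 1.1 mM; the very flask that is asked about, followed so far
- flask: substrate 0.50 M; coupling partner 0.600 M; free catalyst 2.5 mM; second catalyst 1.1 mM; time 4.0 d

south run (percent of the substrate charged)

| time / h | over-reaction product / % | target / % | substrate / % |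
|---|---|---|---|
| 1.33 | 1.0 | 5.9 | 66.4 |
| 3.00 | 2.7 | 12.1 | 35.7 |
| 6.00 | 8.1 | 18.8 | 13.3 |
| 10.0 | 16.4 | 24.5 | 4.8 |
| 12.0 | 23.4 | 27.2 | 1.9 |
| 15.0 | 27.1 | 29.8 | 1.5 |

(scatter of a reading: 1 percentage point)

- what was read earlier has a scatter of 1 percentage point, one standard deviation

What can be read from these runs without integrating anything? A running count. I take it that a target carries one coupling partner and that an over-reaction product, made from a target, carries a second one.

So what is the count? It is target plus 2 times over-reaction product, held against the partner budget, the coupling partner charged in percent of the substrate charged: 120%.

How much is spent at the last reading? At 15.0 h the readings give 84.0%. At that average pace the budget lasts until about 21.4 h, which is earlier than 4.0 d, so I expect the asked time to find a stopped flask.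

And the split at the stop? Between 10.0 h and 15.0 h the readings, with their scatter, show target gaining about 0.495 for each unit of over-reaction product. Continuing that split until the budget ends, I reckon over-reaction product at 41.5% and target at 36.9%. That is a share of 52.9%, with over-reaction product ahead.

Where is this thin? At 40 min, which is earlier than the first reading at 1.33 h. If the share grows from zero in step with time, scaling its 3.00 h reading of 18.2% gives about 4.05%.

The forecast gives 14%, 60% and over-reaction product ahead, reasoning that “the 1.2 equivalents run out when target + 2 × over-reaction product = 120”. It names the same leader as I do, but its two shares differ from mine.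

The flask gives 4.30%, 60.1% and over-reaction product ahead.

    coupling partner + catalyst intermediate → second catalyst + target (k = 71.0 M⁻¹ h⁻¹)
    substrate + free catalyst → free catalyst + open intermediate (k = 130 M⁻¹ h⁻¹)
    coupling partner + free catalyst + target → free catalyst + over-reaction product (k = 120 M⁻² h⁻¹)
    second catalyst + open intermediate ⇌ catalyst intermediate (K = 9.80 M⁻¹, k = 2800 M⁻¹ h⁻¹)

At 4.00 d the flask holds 29.9% of target and 45.0% of over-reaction product, a count of 120% against the budget of 120%. Of the coupling partner, the limiting reagent, 0.022% of its charge is left. The neighbouring flask, charged with 0.24 M of coupling partner, has a budget of 48.0%. At 4.00 d it holds 23.7% of target and 12.1% of over-reaction product, a count of 47.9%, and open intermediate holds 64.0% of the substrate charged.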